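The oxan-2-one ring is a triacetate: oxygen sits on C2, C4 and C6, so the ring bonds C3–C4 and C5–C6 are both aldol bonds and C4–C5 is one acetaldehyde unit. The key step makes both bonds in one operation: (E)-crotonaldehyde takes up two acetaldehyde silyl enolates in a catalyst-controlled double Mukaiyama aldol, which sets ring C6 and C4 as a syn-3,5-bis(silyloxy)octenal. Its precursor is only the four-carbon enal and the enol silane. Oxidation and lactonisation give a 6-propenyl lactone, and cross-metathesis with a styryl dimethoxy diene, built from cinnamaldehyde by the same aldol and an allylboration, completes the target.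

Key step: step 1

Assumption: the IDPi (imidodiphosphorimidate) acids are named by the aldehyde face they deliver (IDPi-Re in step 1, IDPi-Si in step 4); their (S,S)/(R,R) descriptors would be assigned on mono-adducts 3 and 9 by Mosher analysis after reduction.

Step 1
Reactants: 1 (E)-but-2-enal (crotonaldehyde); 2 tert-butyldimethyl(vinyloxy)silane (2.4 equiv)
Product: 4 (3S,5R,6E)-3,5-bis[(tert-butyldimethylsilyl)oxy]oct-6-enal, via mono-aldol aldehyde 3 (not isolated)
Conditions: IDPi-Re (2 mol%), toluene, −60 → −20 °C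
Reagents that add atoms: none
Why: The IDPi acid is silylated by 2 to a silylium ion pair that activates 1 as a silyloxocarbenium ion inside the chiral anion pocket; 2 adds 1,2 at the Re face, the silyl group ends on the new oxygen, and the released β-silyloxy aldehyde 3 re-enters the same cycle for a second Re-face addition (double Mukaiyama aldol). The closest known reaction types are the enantioselective single aldolisation of acetaldehyde silyl enolates under confined IDPi acids and the one-pot double aldol cascade of bulky acetaldehyde enol silanes under achiral silylium catalysis. No ring is closed here; the oxan-2-one ring closes in step 3 by 6-exo-trig lactonisation. C5 of 4 (ring C6, R) is set by the catalyst in the first addition and C3 of 4 (ring C4, S) by the same catalyst in the second, and two additions of like sense give the 3,5-syn pattern. The step needs 1,2- over 1,4-addition (the weakly nucleophilic enol silane attacks the oxocarbenium carbon), a stop after the second addition (2.4 equiv of 2, bulk and inductive deactivation of the bis-silyloxy aldehyde) and catalyst control over the small anti bias of 3, for which an IDPi with a pocket wide enough to admit 3 is chosen.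

Step 2
Reactants: 4 (3S,5R,6E)-3,5-bis[(tert-butyldimethylsilyl)oxy]oct-6-enal
Product: 5 (3S,5R,6E)-3,5-bis[(tert-butyldimethylsilyl)oxy]oct-6-enoic acid
Conditions: NaClO2, NaH2PO4, 2-methyl-2-butene, t-BuOH/H2O, 0 °C → rt
Reagents that add atoms: sodium chlorite, [Na+].[O-]Cl=O
Why: Pinnick oxidation should convert the aldehyde to the acid at about pH 4 without touching the silyl ethers, the β-stereocentre or the alkene, whose chlorination is prevented by the hypochlorite scavenger 2-methyl-2-butene.

Step 3
Reactants: 5 (3S,5R,6E)-3,5-bis[(tert-butyldimethylsilyl)oxy]oct-6-enoic acid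
Product: 7 (4S,6R)-4-hydroxy-6-[(1E)-prop-1-en-1-yl]oxan-2-one, via dihydroxy acid 6 (not isolated)
Conditions: HF·pyridine, THF/pyridine, 0 °C → rt; then PPTS (cat.), toluene, 40 °C
Reagents that add atoms: none
Why: Fluoride-mediated silyl ether cleavage frees diol acid 6, whose C5 hydroxyl should close the six-membered ring by acid-catalysed lactonisation (6-exo-trig; the four-membered alternative through the C3 hydroxyl is strained), with no change at either stereocentre.

Step 4
Reactants: 8 (E)-3-phenylprop-2-enal (cinnamaldehyde); 2 tert-butyldimethyl(vinyloxy)silane (1.3 equiv)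
Product: 9 (3S,4E)-3-[(tert-butyldimethylsilyl)oxy]-5-phenylpent-4-enal
Conditions: IDPi-Si (confined, 1 mol%), toluene, −60 °C
Reagents that add atoms: none
Why: This is the enantioselective Mukaiyama aldol (single aldolisation) of an acetaldehyde silyl enolate under a confined IDPi acid, in which the silylium-activated aldehyde is attacked at its Si face inside the chiral anion pocket (setting C3 as S) and the pocket rejects the bulkier β-silyloxy aldehyde product so that the reaction stops after one addition.

Step 5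
Reactants: 9 (3S,4E)-3-[(tert-butyldimethylsilyl)oxy]-5-phenylpent-4-enal
Product: 11 (4R,6S,7E)-6-[(tert-butyldimethylsilyl)oxy]-8-phenylocta-1,7-dien-4-ol, via borinate ester 10 (not isolated)
Conditions: (+)-Ipc2B(allyl), Et2O, −78 °C; then NaOH, H2O2, 0 °C → rt
Reagents that add atoms: (+)-B-allyldiisopinocampheylborane (from (−)-α-pinene), C=CCB([C@H]1C[C@H]2C[C@@H]([C@@H]1C)C2(C)C)[C@H]1C[C@H]2C[C@@H]([C@@H]1C)C2(C)C
Why: In this Brown allylation the allyl group is transferred through a chair six-membered transition state in which the isopinocampheyl groups direct attack to the Re face of the aldehyde, so the new carbinol should be R (1,3-anti to the silyloxy centre) by reagent control, and alkaline peroxide then cleaves borinate 10.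

Step 6
Reactants: 11 (4R,6S,7E)-6-[(tert-butyldimethylsilyl)oxy]-8-phenylocta-1,7-dien-4-ol
Product: 12 (1E,3S,5R)-1-phenylocta-1,7-diene-3,5-diol
Conditions: TBAF, THF, 0 °C → rt
Reagents that add atoms: none
Why: Fluoride cleaves the Si–O bond of the secondary allylic silyl ether (desilylation) and should leave both stereocentres and both alkenes untouched.

Step 7
Reactants: 12 (1E,3S,5R)-1-phenylocta-1,7-diene-3,5-diol
Product: 13 [(1E,3S,5R)-3,5-dimethoxyocta-1,7-dien-1-yl]benzene
Conditions: NaH, MeI, THF/DMF, 0 °C → rt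
Reagents that add atoms: iodomethane, CI
Why: In this Williamson ether synthesis both sodium alkoxides are methylated by iodomethane with retention at carbon, because no C–O bond of a stereocentre is broken.

Step 8
Reactants: 7 (4S,6R)-4-hydroxy-6-[(1E)-prop-1-en-1-yl]oxan-2-one (1.5 equiv); 13 [(1E,3S,5R)-3,5-dimethoxyocta-1,7-dien-1-yl]benzene
Product: 14 (4S,6R)-6-[(1E,4R,6S,7E)-4,6-dimethoxy-8-phenylocta-1,7-dien-1-yl]-4-hydroxyoxan-2-one
Conditions: Hoveyda–Grubbs II (5 mol%), CH2Cl2, 40 °C
Reagents that add atoms: none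
Why: Olefin cross-metathesis between the unhindered terminal alkene of 13 and the allylically oxygenated propenyl group of 7 should release propene and give the E-alkene under thermodynamic control, while the styryl alkene (1,2-disubstituted, conjugated and flanked by a branched allylic ether) reacts much more slowly and the free hydroxyl and lactone are tolerated by the ruthenium carbene.

Compound list
1 | (E)-but-2-enal (crotonaldehyde) | C/C=C/C=O | starting material
2 | tert-butyldimethyl(vinyloxy)silane | C=CO[Si](C)(C)C(C)(C)C | starting material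
3 | (3R,4E)-3-[(tert-butyldimethylsilyl)oxy]hex-4-enal | C/C=C/[C@H](O[Si](C)(C)C(C)(C)C)CC=O | intermediate
4 | (3S,5R,6E)-3,5-bis[(tert-butyldimethylsilyl)oxy]oct-6-enal | C/C=C/[C@H](O[Si](C)(C)C(C)(C)C)C[C@H](O[Si](C)(C)C(C)(C)C)CC=O | intermediate
5 | (3S,5R,6E)-3,5-bis[(tert-butyldimethylsilyl)oxy]oct-6-enoic acid | C/C=C/[C@H](O[Si](C)(C)C(C)(C)C)C[C@H](O[Si](C)(C)C(C)(C)C)CC(=O)O | intermediate
6 | (3S,5R,6E)-3,5-dihydroxyoct-6-enoic acid | C/C=C/[C@H](O)C[C@H](O)CC(=O)O | intermediate
7 | (4S,6R)-4-hydroxy-6-[(1E)-prop-1-en-1-yl]oxan-2-one | C/C=C/[C@H]1C[C@H](O)CC(=O)O1 | intermediate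
8 | (E)-3-phenylprop-2-enal (cinnamaldehyde) | O=C/C=C/c1ccccc1 | starting material
9 | (3S,4E)-3-[(tert-butyldimethylsilyl)oxy]-5-phenylpent-4-enal | O=CC[C@@H](/C=C/c1ccccc1)O[Si](C)(C)C(C)(C)C | intermediate
10 | (4R,6S,7E)-6-[(tert-butyldimethylsilyl)oxy]-8-phenylocta-1,7-dien-4-yl bis(isopinocampheyl)borinate | C=CC[C@@H](OB([C@H]1C[C@H]2C[C@@H]([C@@H]1C)C2(C)C)[C@H]1C[C@H]2C[C@@H]([C@@H]1C)C2(C)C)C[C@@H](/C=C/c1ccccc1)O[Si](C)(C)C(C)(C)C | intermediate
11 | (4R,6S,7E)-6-[(tert-butyldimethylsilyl)oxy]-8-phenylocta-1,7-dien-4-ol | C=CC[C@@H](O)C[C@@H](/C=C/c1ccccc1)O[Si](C)(C)C(C)(C)C | intermediate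
12 | (1E,3S,5R)-1-phenylocta-1,7-diene-3,5-diol | C=CC[C@@H](O)C[C@@H](/C=C/c1ccccc1)O | intermediate
13 | [(1E,3S,5R)-3,5-dimethoxyocta-1,7-dien-1-yl]benzene | C=CC[C@@H](OC)C[C@@H](/C=C/c1ccccc1)OC | intermediate
14 | (4S,6R)-6-[(1E,4R,6S,7E)-4,6-dimethoxy-8-phenylocta-1,7-dien-1-yl]-4-hydroxyoxan-2-one | CO[C@H](C/C=C/[C@H]1C[C@H](O)CC(=O)O1)C[C@@H](/C=C/c1ccccc1)OC | target

Total step count: 8
Longest linear sequence: 5 steps (steps 4, 5, 6, 7, 8)

Steps most likely to fail

Step 1. The double addition may stall at mono-adduct 3 or run on to oligomers, and the catalyst may lose facial control in the second addition to the β-silyloxy aldehyde. The fallback keeps the one-pot double aldol but changes the source of stereocontrol; it sets out from 1 and comes back at 7. Compound 1 is treated with tris(trimethylsilyl)silyl vinyl ether (2.2 equiv) and HNTf2 (0.05 mol%) in CH2Cl2; the very bulky silyl group enforces 3,5-syn induction and stops the chain after two additions, which should give racemic (3S,5R,6E)-3,5-bis{[tris(trimethylsilyl)silyl]oxy}oct-6-enal F1. Pinnick oxidation would give racemic (3S,5R,6E)-3,5-bis{[tris(trimethylsilyl)silyl]oxy}oct-6-enoic acid F2. HF·pyridine followed by catalytic PPTS would give racemic (4S,6R)-4-hydroxy-6-[(1E)-prop-1-en-1-yl]oxan-2-one F3. Preparative chromatography on a chiral stationary phase would then deliver 7.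

Step 8. Coupling of two elaborate partners may be slow, so that homodimerisation of 13, metathesis at the styryl alkene or erosion of the E/Z ratio compete. The fallback makes the union linear; it sets out from 13 and comes back at 14. Cross-metathesis of 13 with an excess of the inexpensive enal 1 (Hoveyda–Grubbs II, CH2Cl2, 40 °C) should give (2E,5R,7S,8E)-5,7-dimethoxy-9-phenylnona-2,8-dienal F4. The double aldol of step 1 (2, IDPi-Re) applied to this enal would give (3S,5R,6E,9R,11S,12E)-3,5-bis[(tert-butyldimethylsilyl)oxy]-9,11-dimethoxy-13-phenyltrideca-6,12-dienal F5. Pinnick oxidation would give (3S,5R,6E,9R,11S,12E)-3,5-bis[(tert-butyldimethylsilyl)oxy]-9,11-dimethoxy-13-phenyltrideca-6,12-dienoic acid F6, and HF·pyridine with catalytic PPTS would close the lactone to 14.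

Step 5. Reagent control may be eroded by the β-silyloxy stereocentre, which would show as poor facial selectivity at the new carbinol. The fallback sets the second centre by substrate-directed reduction; it sets out from 9 and comes back at 12. Allylmagnesium bromide (THF, −78 °C) adds to 9 to give the C4-epimeric mixture (6S,7E)-6-[(tert-butyldimethylsilyl)oxy]-8-phenylocta-1,7-dien-4-ol F7. Buffered Dess–Martin oxidation would give (6S,7E)-6-[(tert-butyldimethylsilyl)oxy]-8-phenylocta-1,7-dien-4-one F8, and HF·pyridine would free (6S,7E)-6-hydroxy-8-phenylocta-1,7-dien-4-one F9. Evans–Saksena reduction (Me4NBH(OAc)3, MeCN/AcOH, −30 °C) delivers hydride intramolecularly from the alkoxyborohydride bound at the C6 hydroxyl and should give the 1,3-anti diol 12.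

Further compounds
F1 | step 1 | racemic (3S,5R,6E)-3,5-bis{[tris(trimethylsilyl)silyl]oxy}oct-6-enal | C/C=C/[C@H](O[Si]([Si](C)(C)C)([Si](C)(C)C)[Si](C)(C)C)C[C@H](O[Si]([Si](C)(C)C)([Si](C)(C)C)[Si](C)(C)C)CC=O.C/C=C/[C@@H](O[Si]([Si](C)(C)C)([Si](C)(C)C)[Si](C)(C)C)C[C@@H](O[Si]([Si](C)(C)C)([Si](C)(C)C)[Si](C)(C)C)CC=O
F2 | step 1 | racemic (3S,5R,6E)-3,5-bis{[tris(trimethylsilyl)silyl]oxy}oct-6-enoic acid | C/C=C/[C@H](O[Si]([Si](C)(C)C)([Si](C)(C)C)[Si](C)(C)C)C[C@H](O[Si]([Si](C)(C)C)([Si](C)(C)C)[Si](C)(C)C)CC(=O)O.C/C=C/[C@@H](O[Si]([Si](C)(C)C)([Si](C)(C)C)[Si](C)(C)C)C[C@@H](O[Si]([Si](C)(C)C)([Si](C)(C)C)[Si](C)(C)C)CC(=O)O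
F3 | step 1 | racemic (4S,6R)-4-hydroxy-6-[(1E)-prop-1-en-1-yl]oxan-2-one | C/C=C/[C@H]1C[C@H](O)CC(=O)O1.C/C=C/[C@@H]1C[C@@H](O)CC(=O)O1
F4 | step 8 | (2E,5R,7S,8E)-5,7-dimethoxy-9-phenylnona-2,8-dienal | CO[C@H](C/C=C/C=O)C[C@@H](/C=C/c1ccccc1)OC
F5 | step 8 | (3S,5R,6E,9R,11S,12E)-3,5-bis[(tert-butyldimethylsilyl)oxy]-9,11-dimethoxy-13-phenyltrideca-6,12-dienal | CO[C@H](C/C=C/[C@H](O[Si](C)(C)C(C)(C)C)C[C@H](O[Si](C)(C)C(C)(C)C)CC=O)C[C@@H](/C=C/c1ccccc1)OC
F6 | step 8 | (3S,5R,6E,9R,11S,12E)-3,5-bis[(tert-butyldimethylsilyl)oxy]-9,11-dimethoxy-13-phenyltrideca-6,12-dienoic acid | CO[C@H](C/C=C/[C@H](O[Si](C)(C)C(C)(C)C)C[C@H](O[Si](C)(C)C(C)(C)C)CC(=O)O)C[C@@H](/C=C/c1ccccc1)OC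
F7 | step 5 | (6S,7E)-6-[(tert-butyldimethylsilyl)oxy]-8-phenylocta-1,7-dien-4-ol, mixture of C4 epimers | C=CCC(O)C[C@@H](/C=C/c1ccccc1)O[Si](C)(C)C(C)(C)C
F8 | step 5 | (6S,7E)-6-[(tert-butyldimethylsilyl)oxy]-8-phenylocta-1,7-dien-4-one | C=CCC(=O)C[C@@H](/C=C/c1ccccc1)O[Si](C)(C)C(C)(C)C
F9 | step 5 | (6S,7E)-6-hydroxy-8-phenylocta-1,7-dien-4-one | C=CCC(=O)C[C@@H](/C=C/c1ccccc1)O
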